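**Strategy.** Everything rests on cutting the allylic C1'–C2' single bond of the geranyl ether instead of its O–C1' bond (C1' is the OCH2 carbon; the core carries isochromanone numbering). The key step, a nickel/photoredox decarboxylative alkenylation, joins aryloxyacetic acid 11 to (E)-alkenyl iodide 16. Loss of CO2 gives a C1' radical, nickel couples it to C2', and the whole side chain with its C2'=C3' geometry is installed in one operation on the unprotected lactone. It exploits the C6–O–C1'H2 ether unit on aromatic ring A, whose oxygen stabilises the C1' radical. The precursor is the complete (3R,4R)-4-acetoxy lactone (ring B) carrying OCH2CO2H at C6, made by enantioselective oxylactonization of an (E)-propenyl benzoate.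

Key step: step 9

Assumption: the (S,S)-antipode of the lactate-derived aryliodine diacetate, C[C@H](Oc1cccc(O[C@@H](C)C(=O)OC)c1I(OC(C)=O)OC(C)=O)C(=O)OC (from methyl (R)-lactate), is taken to induce the (3R,4R) series in step 5; if the sense of induction is the opposite one, the (R,R)-antipode is used with no other change.

Step 1
Reactants: 1 2,4-dihydroxy-5-methoxybenzaldehyde; 2 tert-butyl bromoacetate
Product: 4 tert-butyl 2-(4-formyl-2,5-dimethoxyphenoxy)acetate, via monoalkylated phenol 3 (not isolated)
Conditions: 2 (1.05 equiv), K2CO3, DMF, rt; then MeI (excess), 50 °C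
Reagents that add atoms: iodomethane, CI
Why: Williamson etherification in which the free 4-OH (para to the formyl group) is alkylated first by the bromoacetate while the 2-OH is held in a hydrogen-bonded chelate with the aldehyde, after which the chelated 2-OH is methylated by excess iodomethane on warming.

Step 2
Reactants: 4 tert-butyl 2-(4-formyl-2,5-dimethoxyphenoxy)acetate
Product: 5 4-(2-tert-butoxy-2-oxoethoxy)-2,5-dimethoxybenzoic acid
Conditions: NaClO2, NaH2PO4, 2-methyl-2-butene, t-BuOH/H2O, rt
Reagents that add atoms: sodium chlorite, [Na+].[O-]Cl=O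
Why: Pinnick oxidation should convert the aryl aldehyde into the acid under buffered conditions that leave the tert-butyl ester and the aryl ethers untouched, with 2-methyl-2-butene trapping hypochlorous acid so that the electron-rich ring is not chlorinated.

Step 3
Reactants: 5 4-(2-tert-butoxy-2-oxoethoxy)-2,5-dimethoxybenzoic acid; 6 allyl acetate
Product: 8 methyl 2-allyl-4-(2-tert-butoxy-2-oxoethoxy)-3,6-dimethoxybenzoate, via ortho-allyl acid 7 (not isolated)
Conditions: [Ru(p-cymene)Cl2]2 (cat.), K3PO4, MeCN, 50 °C; then K2CO3, MeI, DMF, rt
Reagents that add atoms: iodomethane, CI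
Why: Carboxylate-directed ortho-C–H allylation by the divalent ruthenium catalyst (cycloruthenation, insertion of allyl acetate, β-acetoxy elimination) should take place at the only ortho C–H the carboxylate can reach, and the acid is then O-methylated in the same flask for isolation.

Step 4
Reactants: 8 methyl 2-allyl-4-(2-tert-butoxy-2-oxoethoxy)-3,6-dimethoxybenzoate
Product: 9 methyl 4-(2-tert-butoxy-2-oxoethoxy)-3,6-dimethoxy-2-[(E)-prop-1-enyl]benzoate
Conditions: RuHCl(CO)(PPh3)3 (cat.), toluene, 80 °C
Reagents that add atoms: none
Why: Ruthenium hydride-catalysed alkene isomerization (hydrometalation, β-hydride elimination) should move the double bond into conjugation with the arene and deliver the thermodynamically preferred E-propenyl isomer.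

Step 5
Reactants: 9 methyl 4-(2-tert-butoxy-2-oxoethoxy)-3,6-dimethoxy-2-[(E)-prop-1-enyl]benzoate
Product: 10 tert-butyl 2-{[(3R,4R)-4-acetoxy-5,8-dimethoxy-3-methyl-1-oxoisochroman-6-yl]oxy}acetate
Conditions: (S,S)-ArI(OAc)2 (Ar = 2,6-bis[(1S)-1-(methoxycarbonyl)ethoxy]phenyl; 1.3 equiv), BF3·OEt2, AcOH, CH2Cl2, −78 → −40 °C
Reagents that add atoms: acetic acid, CC(=O)O
Why: Enantioselective endo-selective oxylactonization with a chiral trivalent iodine reagent, in which the BF3-activated iodane adds to one alkene face, the ester carbonyl oxygen closes the six-membered ring at C3 anti to iodine, and acetate displaces the iodanyl group at benzylic C4 with inversion, so that the two C–O bonds are formed syn across the E-alkene (cis-3,4) with the absolute sense (3R,4R) set by the lactate stereocentres of the reagent and the ester methyl lost from the oxocarbenium ion.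

Step 6
Reactants: 10 tert-butyl 2-{[(3R,4R)-4-acetoxy-5,8-dimethoxy-3-methyl-1-oxoisochroman-6-yl]oxy}acetate
Product: 11 2-{[(3R,4R)-4-acetoxy-8-hydroxy-5-methoxy-3-methyl-1-oxoisochroman-6-yl]oxy}acetic acid
Conditions: BCl3 (3 equiv), CH2Cl2, −78 → 0 °C; aqueous work-up
Reagents that add atoms: none
Why: Lewis acid dealkylation in which BCl3 chelated between the lactone carbonyl and the peri 8-methoxy group should cleave that methyl ether selectively (the 5-methoxy group is not chelated) and the same reagent cleaves the tert-butyl ester through the tert-butyl cation, while the secondary acetate and the lactone are expected to survive at low temperature.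

Step 7
Reactants: 12 5-bromo-2-methylpent-2-ene; 13 lithium acetylide–ethylenediamine complex
Product: 14 6-methylhept-5-en-1-yne
Conditions: DMSO, 10 °C → rt
Reagents that add atoms: none
Why: SN2 alkylation of lithium acetylide by the primary homoallylic bromide in a dipolar aprotic solvent.

Step 8
Reactants: 14 6-methylhept-5-en-1-yne
Product: 16 (E)-1-iodo-2,6-dimethylhepta-1,5-diene, via alkenylalane 15 (not isolated)
Conditions: Me3Al (2 equiv), Cp2ZrCl2 (cat.), CH2Cl2, 0 °C → rt; then I2, THF, −30 → 0 °C
Reagents that add atoms: trimethylaluminium, C[Al](C)C; iodine, II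
Why: Negishi zirconium-catalysed carboalumination adds methyl and aluminium syn across the terminal alkyne with methyl on the internal carbon, and iodinolysis of the C–Al bond proceeds with retention, which fixes the E geometry of the trisubstituted alkenyl iodide.

Step 9
Reactants: 11 2-{[(3R,4R)-4-acetoxy-8-hydroxy-5-methoxy-3-methyl-1-oxoisochroman-6-yl]oxy}acetic acid; 16 (E)-1-iodo-2,6-dimethylhepta-1,5-diene
Product: 17 (3R,4R)-6-{[(2E)-3,7-dimethylocta-2,6-dien-1-yl]oxy}-8-hydroxy-5-methoxy-3-methyl-1-oxoisochroman-4-yl acetate (target)
Conditions: Ir[dF(CF3)ppy]2(dtbbpy)PF6 (1 mol %), NiCl2·glyme (5 mol %), dtbbpy (5 mol %), Cs2CO3 (0.55 equiv), 16 (1.5 equiv), degassed DMSO, blue LEDs, rt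
Reagents that add atoms: none
Why: The photoexcited trivalent iridium complex oxidizes the caesium carboxylate of 11, CO2 is lost, and the resulting oxygen-stabilised C1' radical is captured by the nickel centre that has inserted into the C–I bond of 16; reductive elimination from trivalent nickel then forms the C1'–C2' bond and the reduced photocatalyst returns nickel to its zerovalent state. The closest known reaction type is the metallaphotoredox decarboxylative alkenylation of α-oxy carboxylic acids with vinyl halides. No ring is closed and no stereocentre is formed; the E geometry at C2'=C3' is set in step 8 and should be carried through, since oxidative addition and reductive elimination at the alkenyl carbon are stereoretentive. The step needs oxidation of the carboxylate in preference to the 8-hydroxyl, which is secured by using only enough Cs2CO3 to form the carboxylate, so that the phenol stays protonated and hydrogen-bonded to the lactone carbonyl. It also needs coupling to outrun ionization of the product allylic aryl ether by zerovalent nickel, which the trisubstituted alkene, the room temperature and the excess of 16 should ensure. The coupling is placed last because the side-chain alkenes would not survive the iodane of step 5, while the acetate, lactone and both stereocentres are inert to these neutral conditions.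

**Compound list**
1 | 2,4-dihydroxy-5-methoxybenzaldehyde | COc1cc(C=O)c(O)cc1O | starting material
2 | tert-butyl bromoacetate | CC(C)(C)OC(=O)CBr | starting material
3 | tert-butyl 2-(4-formyl-5-hydroxy-2-methoxyphenoxy)acetate | COc1cc(C=O)c(O)cc1OCC(=O)OC(C)(C)C | intermediate
4 | tert-butyl 2-(4-formyl-2,5-dimethoxyphenoxy)acetate | COc1cc(C=O)c(OC)cc1OCC(=O)OC(C)(C)C | intermediate
5 | 4-(2-tert-butoxy-2-oxoethoxy)-2,5-dimethoxybenzoic acid | COc1cc(C(=O)O)c(OC)cc1OCC(=O)OC(C)(C)C | intermediate
6 | allyl acetate | CC(=O)OCC=C | starting material
7 | 2-allyl-4-(2-tert-butoxy-2-oxoethoxy)-3,6-dimethoxybenzoic acid | C=CCc1c(OC)c(OCC(=O)OC(C)(C)C)cc(OC)c1C(=O)O | intermediate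
8 | methyl 2-allyl-4-(2-tert-butoxy-2-oxoethoxy)-3,6-dimethoxybenzoate | C=CCc1c(OC)c(OCC(=O)OC(C)(C)C)cc(OC)c1C(=O)OC | intermediate
9 | methyl 4-(2-tert-butoxy-2-oxoethoxy)-3,6-dimethoxy-2-[(E)-prop-1-enyl]benzoate | C/C=C/c1c(OC)c(OCC(=O)OC(C)(C)C)cc(OC)c1C(=O)OC | intermediate
10 | tert-butyl 2-{[(3R,4R)-4-acetoxy-5,8-dimethoxy-3-methyl-1-oxoisochroman-6-yl]oxy}acetate | COc1c(OCC(=O)OC(C)(C)C)cc(OC)c2c1[C@@H](OC(C)=O)[C@@H](C)OC2=O | intermediate
11 | 2-{[(3R,4R)-4-acetoxy-8-hydroxy-5-methoxy-3-methyl-1-oxoisochroman-6-yl]oxy}acetic acid | COc1c(OCC(=O)O)cc(O)c2c1[C@@H](OC(C)=O)[C@@H](C)OC2=O | intermediate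
12 | 5-bromo-2-methylpent-2-ene | CC(C)=CCCBr | starting material
13 | lithium acetylide–ethylenediamine complex | [Li+].[C-]#C.NCCN | starting material
14 | 6-methylhept-5-en-1-yne | CC(C)=CCCC#C | intermediate
15 | [(E)-2,6-dimethylhepta-1,5-dienyl]dimethylalane | C[Al](C)/C=C(\C)CCC=C(C)C | intermediate
16 | (E)-1-iodo-2,6-dimethylhepta-1,5-diene | I/C=C(\C)CCC=C(C)C | intermediate
17 | (3R,4R)-6-{[(2E)-3,7-dimethylocta-2,6-dien-1-yl]oxy}-8-hydroxy-5-methoxy-3-methyl-1-oxoisochroman-4-yl acetate | COc1c(OC/C=C(\C)CCC=C(C)C)cc(O)c2c1[C@@H](OC(C)=O)[C@@H](C)OC2=O | target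

**Totals.** Total step count: 9. Longest linear sequence: 7 steps (steps 1–6 and step 9, from 1); steps 7–8 make the side-chain fragment.

**Steps most likely to fail**

1. Step 9 (key step). The free 8-hydroxyl may quench the photocatalyst or donate a hydrogen atom to the C1' radical, and zerovalent nickel may ionize the newly formed allylic aryl ether; either process would erode the coupling. The fallback sets out from 11 and 16 and comes back at 17, forming the same C1'–C2' bond by a reductive, light-free and base-free radical route. Acid 11 is condensed with N-hydroxyphthalimide (N,N'-diisopropylcarbodiimide, cat. DMAP, CH2Cl2) to the redox-active N-hydroxyphthalimide ester F1. Iodide 16 is converted by iodine–lithium exchange (t-BuLi, −78 °C) and ZnCl2 into the (E)-alkenylzinc chloride F2, used in excess so that one equivalent is spent on the phenol. Ni(acac)2 and 2,2'-bipyridine in THF/DMF at rt should then join F1 and F2 with loss of CO2 and phthalimide (nickel-catalysed decarboxylative alkenylation of a redox-active ester) to give 17.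

2. Step 5. Facial discrimination may be poor at the twisted, doubly ortho-substituted styrene, syn stereospecificity may be lost through an open benzylic cation stabilised by the ortho methoxy group, and the trialkoxyarene may undergo single-electron oxidation by the activated iodane. The fallback sets out from 9 and comes back at 10. The same syn-oxylactonization is run with achiral PhI(OAc)2 (BF3·OEt2, AcOH, CH2Cl2, −78 → −40 °C) to give the racemic cis-lactone F3, from which any trans isomer is removed by chromatography on silica. F3 is then resolved by preparative chromatography on a cellulose tris(3,5-dimethylphenylcarbamate) stationary phase, the (3R,4R) antipode being 10. This moves enantiocontrol from the reagent to a separation.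

3. Step 6. The boron Lewis acid may ionize or cleave the benzylic 4-acetate and may over-demethylate at the 5-methoxy group. The fallback sets out from 10 and comes back at 11, splitting the unveiling into two orthogonal operations without a boron halide. Acidolysis (CF3CO2H, CH2Cl2, rt) removes only the tert-butyl group and should give the 8-O-methyl acid F4. MgI2·OEt2 in THF/toluene at 50 °C then forms a magnesium chelate between the lactone carbonyl and the 8-methoxy oxygen, and iodide removes that methyl group by SN2 to give 11.

**Further compounds**
F1 | step 9 | 1,3-dioxoisoindolin-2-yl 2-{[(3R,4R)-4-acetoxy-8-hydroxy-5-methoxy-3-methyl-1-oxoisochroman-6-yl]oxy}acetate | COc1c(OCC(=O)ON3C(=O)c4ccccc4C3=O)cc(O)c2c1[C@@H](OC(C)=O)[C@@H](C)OC2=O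
F2 | step 9 | [(E)-2,6-dimethylhepta-1,5-dienyl]zinc chloride | Cl[Zn]/C=C(\C)CCC=C(C)C
F3 | step 5 | racemic cis-lactone (10 together with its (3S,4S) antipode) | COc1c(OCC(=O)OC(C)(C)C)cc(OC)c2c1[C@@H](OC(C)=O)[C@@H](C)OC2=O.COc1c(OCC(=O)OC(C)(C)C)cc(OC)c2c1[C@H](OC(C)=O)[C@H](C)OC2=O
F4 | step 6 | 2-{[(3R,4R)-4-acetoxy-5,8-dimethoxy-3-methyl-1-oxoisochroman-6-yl]oxy}acetic acid | COc1c(OCC(=O)O)cc(OC)c2c1[C@@H](OC(C)=O)[C@@H](C)OC2=O
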